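1. The grey run stood at 20.36 mM of X after 180 h, and the ochre flask has the same charge. Your decision is whether to change that charge or leave it and wait the 1100 h.

| flask | Q | G | X | time |
|---|---|---|---|---|
| grey | 50.0 mM | 55.0 mM |  |  |
| amber | 20.0 mM | 25.0 mM |  |  |
| green | 50.0 mM | 55.0 mM | 25.0 mM |  |
| teal | 150 mM | 55.0 mM |  |  |
| ochre | 50.0 mM | 55.0 mM |  | 1100 h |

| run | time / h | [X] / mM |
|---|---|---|
| grey run | 8.0 | 6.06 |
| grey run | 24 | 12.40 |
| grey run | 46 | 16.19 |
| grey run | 74 | 18.23 |
| grey run | 110 | 19.69 |
| grey run | 140 | 20.13 |
| grey run | 180 | 20.36 |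
| amber run | 8.0 | 0.99 |
| amber run | 24 | 1.92 |
| amber run | 46 | 3.40 |
| amber run | 74 | 3.25 |
| amber run | 110 | 3.98 |
| amber run | 140 | 4.32 |
| amber run | 180 | 4.36 |
| green run | 8.0 | 31.58 |
| green run | 24 | 37.65 |
| green run | 46 | 41.41 |
| green run | 74 | 43.31 |
| green run | 110 | 44.68 |
| green run | 140 | 44.88 |
| green run | 180 | 45.50 |
| teal run | 8.0 | 16.32 |
| teal run | 24 | 27.84 |
| teal run | 46 | 32.77 |
| teal run | 74 | 35.12 |
| teal run | 110 | 36.67 |
| teal run | 140 | 37.10 |
| teal run | 180 | 37.28 |

(readings scatter by 0.2 mM)

- Overall: Q + G -> X.
- Constant volume, constant temperature.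
- Bound and free are read together.
- "The second partner" is G.
- An order is taken over about fifteen percent of the charge, up and down.

- the exponent of [Q] in the starting rate at the charge of the grey run (at the point where two percent of the Q have become X) (one fixed amount of X, the same in the runs compared)
- the exponent of [G] in the starting rate at the charge of the grey run (at the point where two percent of the Q have become X)
- X in the ochre run at 1100 h, as a share of the Q charged

2. Count turnovers. At its last reading the grey run has made X equal to 40.7 % of the Q charged.

3. The green run started with 25.0 mM of X and gained 20.5 mM, close to the grey gain, given a scatter of 0.2 mM per reading. Adding X is therefore not worth trying.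

4. In the grey run the last gap between readings, 0.230 mM, is half the gap before it, 0.440 mM. Both gaps carry that scatter. If the halving continues, the later gaps add up to about one more last gap.

5. My own reckoning: call the final X per G charged the turnover count, 0.374. For the ochre flask this gives 20.6 mM of X, or 41.2 % of its Q.

6. The teal run, with the same G but 150 mM of Q, reached a count of 0.678 at 180 h, higher than the grey count. That is a different flask, though. The ochre charge stays as it is, and you take the reading at 1100 h.

7. The forecast gives 41.2 %, with a range of 40.3 % to 45 %, and exponents of 0.95 for [Q] and 1.2 for [G]. On the range it says: “A slow uncatalysed creep can't be excluded, so the upper range is wider”.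

    2 G ⇌ G2, settled at all times (7.760 L mol⁻¹)
    Q + G2 → X + G (2.182 L mol⁻¹ h⁻¹)
    2 G → Ek (0.3744 L mol⁻¹ h⁻¹)
    Q → Oz (0.004464 h⁻¹)

The ochre flask gives 42.2 %, with exponents of 1.1 for [Q] and 1.5 for [G], the second higher than the forecast's 1.2. That share is 21.1 mM of X, a turnover count of 0.384, or 1.02 times 0.374. In the teal run the X made comes to a quarter of the Q charged at 180 h, a turnover count of 0.682, which is 1.82 times 0.374.

The readings are calculated for an exercise; noise was put on by code.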